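The plan rests on cutting the two biaryl bonds of the fully substituted ring C, C3–ring D and C5–ring E. These two carbons flank the C4 oxygen just as the two C–H carbons of 2,6-dichloro-1,4-benzoquinone flank one carbonyl, and rings D and E are simple 1,3,5-trioxygenated benzenes. One telescoped Lewis acid/oxidant operation therefore joins two molecules of 1,3,5-trimethoxybenzene to this commercial quinone. It delivers the whole D–C–E terphenyl with the C1 and C4 oxygens in place and the C2 and C6 chlorides as latent oxygens. Ring B is later attached to O1 by SNAr on a fluorobenzaldehyde, whose formyl-bearing carbon then becomes the carbon whose oxygen carries ring A.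

Key step: step 1

Remarks on the chemistry:
- **Locants.** In ring C, C1 bears the oxygen to ring B, C2/C4/C6 bear OH, and C3/C5 bear rings D/E. In ring B, C1 bears the oxygen to ring A, C2 and C4 bear OH, and C6 bears the oxygen to ring C.
- **Stereochemistry.** The target has no stereocentre. Rings D and E are symmetric about their biaryl bonds, so no stereodescriptor arises.
- **Ring A polarity.** The bridging oxygen of the A–B ether belongs to ring B, so ring A has to enter as an aryl electrophile.
- **Ring C redox liability.** The ring C hydroquinone is a strong reductant. Its C4 oxygen is therefore capped, and a non-oxidising ring B electrophile is used.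

Step 1
Reactants: 1 2,6-dichloro-1,4-benzoquinone; 2 1,3,5-trimethoxybenzene (two equivalents in total)
Product: 6 2,6-dichloro-3,5-bis(2,4,6-trimethoxyphenyl)-1,4-benzoquinone, via monoaryl hydroquinone 3 (not isolated), via monoaryl quinone 4 (not isolated), via diaryl hydroquinone 5 (not isolated)
Conditions: 2 (1.1 equiv), BF3·OEt2 (0.3 equiv), CH2Cl2, −20 → 0 °C; Ag2O (1.5 equiv), rt, filter (Celite); 2 (1.2 equiv), BF3·OEt2 (0.3 equiv), CH2Cl2, 0 °C → rt; Ag2O (1.5 equiv), rt
Reagents that add atoms: none
Why: BF3 coordination lowers the LUMO of quinone 1, a ring carbon of 2 attacks C3 (the unsubstituted carbon β to the chlorine-flanked C1 carbonyl), and loss of the arenium proton plus enolisation gives hydroquinone 3; Ag2O returns 3 to quinone 4, whose last C–H carbon (C5) takes the second arene in the same way to give 5 and, after the second Ag2O treatment, 6. The closest known reaction type is the acid-promoted Friedel–Crafts (Michael-type) arylation of halobenzoquinones by indoles and polyalkoxybenzenes followed by reoxidation. No ring is closed and no stereocentre or stereogenic axis is created, because each 2,4,6-trimethoxyphenyl group is symmetric about its new bond. The step needs attack at the C–H rather than the C–Cl carbons, which is secured because soft carbon nucleophiles prefer the less hindered unsubstituted position whose developing enolate is stabilised by the α-chlorine, while chlorine lone-pair donation blunts C2 and C6. It also needs each arene to react only once, which follows from the steric shielding and, in the quinone state, the electron withdrawal imposed by the new substituent, and from keeping free 2 in slight excess. Since rings D and E are identical, monoadduct, bisadduct and any 2,6-dichlorohydroquinone formed by redox exchange all funnel to 6 in the second cycle.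

Step 2
Reactants: 6 2,6-dichloro-3,5-bis(2,4,6-trimethoxyphenyl)-1,4-benzoquinone
Product: 7 2,6-dimethoxy-3,5-bis(2,4,6-trimethoxyphenyl)-1,4-benzoquinone
Conditions: NaOMe (2.5 equiv), MeOH–THF, 0 → 40 °C
Reagents that add atoms: sodium methoxide, [Na+].[O-]C
Why: Each C–Cl carbon is the β-carbon of an enone running to the C4 carbonyl, i.e. a vinylogous acyl chloride, so methoxide should replace both chlorides by conjugate addition–elimination (as in the exhaustive methanolysis of chloranil), while the aryl-bearing C3 and C5 offer no leaving group.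

Step 3
Reactants: 7 2,6-dimethoxy-3,5-bis(2,4,6-trimethoxyphenyl)-1,4-benzoquinone
Product: 9 4-(benzyloxy)-3,5-dimethoxy-2,6-bis(2,4,6-trimethoxyphenyl)phenol, via hydroquinone 8 (not isolated)
Conditions: Na2S2O4, THF–H2O, rt, Ar; extract; BnBr (1.0 equiv), K2CO3, DMF, rt, Ar
Reagents that add atoms: benzyl bromide, BrCc1ccccc1
Why: Dithionite reduction followed by a Williamson etherification with one equivalent of benzyl bromide should alkylate only the C1 hydroxyl, which sits between two methoxy groups, because the C4 hydroxyl is buried between the ortho,ortho′-dimethoxylated rings D and E; carrying 8 on without isolation avoids its aerial reoxidation.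

Step 4
Reactants: 9 4-(benzyloxy)-3,5-dimethoxy-2,6-bis(2,4,6-trimethoxyphenyl)phenol
Product: 10 2-(benzyloxy)-1,3,5-trimethoxy-4,6-bis(2,4,6-trimethoxyphenyl)benzene
Conditions: NaH, MeI, DMF, 0 °C → rt
Reagents that add atoms: iodomethane, CI
Why: In this Williamson methylation, irreversible deprotonation and the smallest possible electrophile should overcome the shielding of the C4 phenoxide, and capping this oxygen removes the hydroquinone redox liability before the ether-forming steps.

Step 5
Reactants: 10 2-(benzyloxy)-1,3,5-trimethoxy-4,6-bis(2,4,6-trimethoxyphenyl)benzene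
Product: 11 2,4,6-trimethoxy-3,5-bis(2,4,6-trimethoxyphenyl)phenol
Conditions: H2 (1 atm), Pd/C, EtOAc–MeOH, rt
Reagents that add atoms: none
Why: Catalytic hydrogenolysis of the benzyl ether frees the C1 hydroxyl alone, since methyl ethers and the biaryl bonds are inert to H2 over Pd/C.

Step 6
Reactants: 12 1-fluoro-3,5-dimethoxybenzene
Product: 14 2-fluoro-4,6-dimethoxybenzaldehyde, via aryl iminium chloride 13 (not isolated)
Conditions: POCl3, DMF, 0 → 60 °C; then H2O, 0 °C → rt
Reagents that add atoms: N,N-dimethylformamide, CN(C)C=O (formyl carbon); water, O (formyl oxygen)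
Why: Vilsmeier–Haack formylation should strike the position ortho to one methoxy group and para to the other rather than the more crowded site between both methoxy groups, the usual outcome for 5-substituted 1,3-dimethoxybenzenes.

Step 7
Reactants: 11 2,4,6-trimethoxy-3,5-bis(2,4,6-trimethoxyphenyl)phenol; 14 2-fluoro-4,6-dimethoxybenzaldehyde
Product: 15 2-[2,4,6-trimethoxy-3,5-bis(2,4,6-trimethoxyphenyl)phenoxy]-4,6-dimethoxybenzaldehyde
Conditions: Cs2CO3, DMA, 120 °C, Ar
Reagents that add atoms: none
Why: In this nucleophilic aromatic substitution via a Meisenheimer adduct, the fluoride is ortho to the formyl acceptor and meta to both methoxy donors, so the charge is taken up by the aldehyde, only one position can react, and the non-oxidising electrophile tolerates the electron-rich phenoxide of 11.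

Step 8
Reactants: 15 2-[2,4,6-trimethoxy-3,5-bis(2,4,6-trimethoxyphenyl)phenoxy]-4,6-dimethoxybenzaldehyde
Product: 17 2-[2,4,6-trimethoxy-3,5-bis(2,4,6-trimethoxyphenyl)phenoxy]-4,6-dimethoxyphenol, via aryl formate 16 (not isolated)
Conditions: mCPBA (1.3 equiv), CH2Cl2, 0 °C → rt; aq NaHCO3 wash; K2CO3 (0.2 equiv), MeOH, rt
Reagents that add atoms: mCPBA, OOC(=O)c1cccc(Cl)c1
Why: In this Baeyer–Villiger (Dakin-type) oxidation the very electron-rich ring B migrates in the Criegee adduct in preference to hydride, and mild methanolysis of formate 16 unmasks the C1 hydroxyl of ring B with its C2 and C4 oxygens already methylated, so no hydroxyl differentiation on ring B is needed.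

Step 9
Reactants: 17 2-[2,4,6-trimethoxy-3,5-bis(2,4,6-trimethoxyphenyl)phenoxy]-4,6-dimethoxyphenol; 18 1-iodo-3,5-dimethoxybenzene
Product: 19 2-[2-(3,5-dimethoxyphenoxy)-3,5-dimethoxyphenoxy]-1,3,5-trimethoxy-4,6-bis(2,4,6-trimethoxyphenyl)benzene (tridecamethyl ether of the target)
Conditions: CuI (20 mol %), picolinic acid (40 mol %), K3PO4, DMSO, 90 °C, Ar
Reagents that add atoms: none
Why: This Ullmann-type C–O coupling uses the CuI/picolinic acid system devised for di-ortho-substituted phenols; iodide 18 is unhindered, 17 has a single free hydroxyl, and exclusion of air protects the electron-rich phenol.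

Step 10
Reactants: 19 tridecamethyl ether of the target
Product: 20 2-[2-(3,5-dihydroxyphenoxy)-3,5-dihydroxyphenoxy]-4,6-bis(2,4,6-trihydroxyphenyl)benzene-1,3,5-triol (CNP0228669.0)
Conditions: BBr3 (30 equiv), CH2Cl2, −78 °C → rt, Ar; ice–water; Sephadex LH-20 under Ar
Reagents that add atoms: none
Why: In this Lewis-acid ether cleavage, BBr3 binds each methoxy oxygen and bromide removes the methyl group by SN2 attack, whereas the two diaryl ether bridges offer no sp3 carbon and survive; the low temperature avoids acid-induced dehydration of the ortho,ortho′-dihydroxybiaryl units to dibenzofurans.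

Compound list
1 | 2,6-dichloro-1,4-benzoquinone | O=C1C=C(Cl)C(=O)C(Cl)=C1 | starting material
2 | 1,3,5-trimethoxybenzene | COc1cc(OC)cc(OC)c1 | starting material
3 | 2,6-dichloro-3-(2,4,6-trimethoxyphenyl)benzene-1,4-diol | Oc1c(Cl)cc(O)c(-c2c(OC)cc(OC)cc2OC)c1Cl | intermediate
4 | 2,6-dichloro-3-(2,4,6-trimethoxyphenyl)-1,4-benzoquinone | O=C1C(Cl)=CC(=O)C(c2c(OC)cc(OC)cc2OC)=C1Cl | intermediate
5 | 2,6-dichloro-3,5-bis(2,4,6-trimethoxyphenyl)benzene-1,4-diol | Oc1c(Cl)c(-c2c(OC)cc(OC)cc2OC)c(O)c(-c2c(OC)cc(OC)cc2OC)c1Cl | intermediate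
6 | 2,6-dichloro-3,5-bis(2,4,6-trimethoxyphenyl)-1,4-benzoquinone | COc1cc(OC)c(C2=C(Cl)C(=O)C(Cl)=C(c3c(OC)cc(OC)cc3OC)C2=O)c(OC)c1 | intermediate
7 | 2,6-dimethoxy-3,5-bis(2,4,6-trimethoxyphenyl)-1,4-benzoquinone | COC1=C(c2c(OC)cc(OC)cc2OC)C(=O)C(c2c(OC)cc(OC)cc2OC)=C(OC)C1=O | intermediate
8 | 2,6-dimethoxy-3,5-bis(2,4,6-trimethoxyphenyl)benzene-1,4-diol | COc1c(O)c(OC)c(-c2c(OC)cc(OC)cc2OC)c(O)c1-c1c(OC)cc(OC)cc1OC | intermediate
9 | 4-(benzyloxy)-3,5-dimethoxy-2,6-bis(2,4,6-trimethoxyphenyl)phenol | COc1c(OCc2ccccc2)c(OC)c(-c2c(OC)cc(OC)cc2OC)c(O)c1-c1c(OC)cc(OC)cc1OC | intermediate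
10 | 2-(benzyloxy)-1,3,5-trimethoxy-4,6-bis(2,4,6-trimethoxyphenyl)benzene | COc1c(OCc2ccccc2)c(OC)c(-c2c(OC)cc(OC)cc2OC)c(OC)c1-c1c(OC)cc(OC)cc1OC | intermediate
11 | 2,4,6-trimethoxy-3,5-bis(2,4,6-trimethoxyphenyl)phenol | COc1c(O)c(OC)c(-c2c(OC)cc(OC)cc2OC)c(OC)c1-c1c(OC)cc(OC)cc1OC | intermediate
12 | 1-fluoro-3,5-dimethoxybenzene | COc1cc(F)cc(OC)c1 | starting material
13 | (2-fluoro-4,6-dimethoxybenzylidene)dimethyliminium chloride | C[N+](C)=Cc1c(F)cc(OC)cc1OC.[Cl-] | intermediate
14 | 2-fluoro-4,6-dimethoxybenzaldehyde | O=Cc1c(F)cc(OC)cc1OC | intermediate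
15 | 2-[2,4,6-trimethoxy-3,5-bis(2,4,6-trimethoxyphenyl)phenoxy]-4,6-dimethoxybenzaldehyde | O=Cc1c(Oc2c(OC)c(-c3c(OC)cc(OC)cc3OC)c(OC)c(-c3c(OC)cc(OC)cc3OC)c2OC)cc(OC)cc1OC | intermediate
16 | 2-[2,4,6-trimethoxy-3,5-bis(2,4,6-trimethoxyphenyl)phenoxy]-4,6-dimethoxyphenyl formate | O=COc1c(Oc2c(OC)c(-c3c(OC)cc(OC)cc3OC)c(OC)c(-c3c(OC)cc(OC)cc3OC)c2OC)cc(OC)cc1OC | intermediate
17 | 2-[2,4,6-trimethoxy-3,5-bis(2,4,6-trimethoxyphenyl)phenoxy]-4,6-dimethoxyphenol | Oc1c(Oc2c(OC)c(-c3c(OC)cc(OC)cc3OC)c(OC)c(-c3c(OC)cc(OC)cc3OC)c2OC)cc(OC)cc1OC | intermediate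
18 | 1-iodo-3,5-dimethoxybenzene | COc1cc(I)cc(OC)c1 | starting material
19 | 2-[2-(3,5-dimethoxyphenoxy)-3,5-dimethoxyphenoxy]-1,3,5-trimethoxy-4,6-bis(2,4,6-trimethoxyphenyl)benzene | COc1cc(OC)cc(Oc2c(OC)cc(OC)cc2Oc2c(OC)c(-c3c(OC)cc(OC)cc3OC)c(OC)c(-c3c(OC)cc(OC)cc3OC)c2OC)c1 | intermediate
20 | 2-[2-(3,5-dihydroxyphenoxy)-3,5-dihydroxyphenoxy]-4,6-bis(2,4,6-trihydroxyphenyl)benzene-1,3,5-triol (CNP0228669.0) | Oc1cc(O)cc(Oc2c(O)cc(O)cc2Oc2c(O)c(-c3c(O)cc(O)cc3O)c(O)c(-c3c(O)cc(O)cc3O)c2O)c1 | target

Total step count: 10. Longest linear sequence: 9 (steps 1–5 and 7–10; step 6 is a one-step side branch).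

Steps most likely to fail

**1. Step 1 (key step).**
- What may go wrong: the second addition stalls on the more crowded and less electrophilic monoaryl quinone. Electron transfer from the arene to the activated quinone may cause oxidative homocoupling of the arene. Partial attack at the C–Cl carbons is also possible.
- Fallback: a cross-coupling of reversed polarity that sets out from 2 and comes back to the route at 10. Compound 2 is lithiated between two methoxy groups (n-BuLi, THF, 0 °C) to (2,4,6-trimethoxyphenyl)lithium F1 and transmetallated with ZnCl2 to (2,4,6-trimethoxyphenyl)zinc chloride F2. In parallel, commercial 2,4,6-trimethoxyphenol is benzylated (BnBr, K2CO3, DMF) to 2-(benzyloxy)-1,3,5-trimethoxybenzene F3. NBS (2 equiv, MeCN, 0 °C) then brominates its two free positions to 1-(benzyloxy)-3,5-dibromo-2,4,6-trimethoxybenzene F4. A double Negishi coupling of F4 with F2 (Pd2(dba)3, RuPhos, THF, 70 °C) should give 10 directly, so that steps 1–4 are bypassed.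

**2. Step 7.**
- What may go wrong: the doubly ortho-substituted phenoxide adds too slowly to a fluoroarene whose formyl acceptor is weakened by two methoxy donors. At the temperature required, methyl transfer from the activated methoxy groups to the phenoxide may then compete.
- Fallback: a room-temperature addition–elimination on a quinone, which sets out from 11 and comes back at 17. 2-Bromo-6-methoxyphenol is oxidised ((KSO3)2NO, KH2PO4, H2O–acetone, Teuber oxidation) to 2-bromo-6-methoxy-1,4-benzoquinone F5. The phenoxide of 11 (K2CO3, MeCN, 0 °C → rt) replaces the bromide to give 2-methoxy-6-[2,4,6-trimethoxy-3,5-bis(2,4,6-trimethoxyphenyl)phenoxy]-1,4-benzoquinone F6. Na2S2O4 (THF–H2O) reduces this to 2-methoxy-6-[2,4,6-trimethoxy-3,5-bis(2,4,6-trimethoxyphenyl)phenoxy]benzene-1,4-diol F7. One equivalent of MeI with K2CO3 in acetone should then methylate the open C4 hydroxyl of ring B in preference to the C1 hydroxyl wedged between the methoxy group and the ring C oxygen. This gives 17 and replaces steps 7 and 8.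

**3. Step 9.**
- What may go wrong: the copper phenoxide of a phenol flanked by a methoxy group and the very bulky ring C aryloxy group forms or turns over sluggishly. Oxidative degradation of the electron-rich phenol may occur at 90 °C.
- Fallback: a metal-free arylation by ligand coupling at trivalent iodine, which sets out from 17 (with 18 and 2 serving to make the reagent) and comes back at 19. Compound 18 is oxidised with mCPBA and TsOH·H2O in MeCN to 1-[hydroxy(tosyloxy)iodo]-3,5-dimethoxybenzene F8. Addition of 2 converts this to (3,5-dimethoxyphenyl)(2,4,6-trimethoxyphenyl)iodonium tosylate F9. Treating 17 with F9 and K2CO3 in toluene at 50 °C should transfer the less electron-rich 3,5-dimethoxyphenyl group to the phenoxide oxygen, the trimethoxyphenyl group acting as the non-transferred ligand, and give 19.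

Further compounds
F1 | step 1 | (2,4,6-trimethoxyphenyl)lithium | [Li]c1c(OC)cc(OC)cc1OC
F2 | step 1 | (2,4,6-trimethoxyphenyl)zinc chloride | Cl[Zn]c1c(OC)cc(OC)cc1OC
F3 | step 1 | 2-(benzyloxy)-1,3,5-trimethoxybenzene | COc1cc(OC)c(OCc2ccccc2)c(OC)c1
F4 | step 1 | 1-(benzyloxy)-3,5-dibromo-2,4,6-trimethoxybenzene | COc1c(Br)c(OC)c(OCc2ccccc2)c(OC)c1Br
F5 | step 7 | 2-bromo-6-methoxy-1,4-benzoquinone | COC1=CC(=O)C=C(Br)C1=O
F6 | step 7 | 2-methoxy-6-[2,4,6-trimethoxy-3,5-bis(2,4,6-trimethoxyphenyl)phenoxy]-1,4-benzoquinone | COC1=CC(=O)C=C(Oc2c(OC)c(-c3c(OC)cc(OC)cc3OC)c(OC)c(-c3c(OC)cc(OC)cc3OC)c2OC)C1=O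
F7 | step 7 | 2-methoxy-6-[2,4,6-trimethoxy-3,5-bis(2,4,6-trimethoxyphenyl)phenoxy]benzene-1,4-diol | COc1cc(O)cc(Oc2c(OC)c(-c3c(OC)cc(OC)cc3OC)c(OC)c(-c3c(OC)cc(OC)cc3OC)c2OC)c1O
F8 | step 9 | 1-[hydroxy(tosyloxy)iodo]-3,5-dimethoxybenzene | COc1cc(OC)cc(I(O)OS(=O)(=O)c2ccc(C)cc2)c1
F9 | step 9 | (3,5-dimethoxyphenyl)(2,4,6-trimethoxyphenyl)iodonium tosylate | COc1cc(OC)cc([I+]c2c(OC)cc(OC)cc2OC)c1.Cc1ccc(S(=O)(=O)[O-])cc1
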